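**Plan**
1. Retrosynthetic cuts: (a) alkyl-ketone carbon to pyrrole C2; (b) diaryl-ketone carbon to arene C3; (c) the CH2–CH2 bond of the side chain, made as C=C.
2. Enabling feature: a resorcinol oxygen, its arene carbon, the chain-bearing arene carbon, the two CH2 groups and the ketone carbon are six atoms in a row. The acyl carbon of cut (a) can therefore be stored as a six-membered aryl lactone (a chroman-2-one ring fused to the arene).
3. This temporary ring activates the acyl carbon and masks the acid and one phenol without a protecting group. It cannot cyclise to an indanone because both ortho carbons bear oxygen, and either phenol oxygen may close it because opening gives the same resorcinol.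
4. Forward order: Wittig/hydrogenation builds the C3 chain on 2,6-dimethoxybenzaldehyde, Friedel–Crafts acylation brings in the first dichloropyrrole, and BBr3/acid closes the lactone. A C2-magnesiated N-Boc-dichloropyrrole then opens it (bond a), and methanolysis removes Boc.
5. 4,5-Dichloropyrrole-2-carboxylic acid supplies both pyrroles with the chlorines in place, once as acyl chloride (electrophile) and once, after iododecarboxylation, as Grignard reagent (nucleophile). No chlorination is needed next to the resorcinol.
6. Stereochemistry: the target has no stereogenic element, so nothing has to be set.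

Key step: step 6

Remark on the chemistry: the SMILES shows no stereocentre, stereogenic axis or stereodefined double bond, so the compound is achiral and "single enantiomer" is taken to mean the constitution as drawn.

**Step 1**
Reactants: 1 2,6-dimethoxybenzaldehyde; 2 methyl (triphenylphosphoranylidene)acetate
Product: 3 methyl (E)-3-(2,6-dimethoxyphenyl)prop-2-enoate
Conditions: PhMe, 110 °C
Reagents that add atoms: none
Why: Wittig olefination with a stabilised ylide should give the E-enoate even from the hindered, electron-rich aldehyde, and the alkene geometry is of no consequence because step 2 saturates the double bond.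

**Step 2**
Reactants: 3 methyl (E)-3-(2,6-dimethoxyphenyl)prop-2-enoate
Product: 4 methyl 3-(2,6-dimethoxyphenyl)propanoate
Conditions: H2 (1 atm), 10% Pd/C, EtOAc, rt
Reagents that add atoms: none
Why: Heterogeneous catalytic hydrogenation saturates the conjugated C=C bond and is placed before any C–Cl bond enters the molecule, so that hydrodechlorination cannot interfere.

**Step 3**
Reactants: 5 4,5-dichloro-1H-pyrrole-2-carboxylic acid; 4 methyl 3-(2,6-dimethoxyphenyl)propanoate
Product: 7 methyl 3-[3-(4,5-dichloro-1H-pyrrole-2-carbonyl)-2,6-dimethoxyphenyl]propanoate, via acid chloride 6 (not isolated)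
Conditions: 5, (COCl)2, DMF (cat.), CH2Cl2, 0 °C → rt, evaporate; then 4, AlCl3 (3 equiv), CH2Cl2, 0 °C → rt; ice/1 M HCl
Reagents that add atoms: oxalyl chloride, O=C(Cl)C(=O)Cl (supplies only the chlorine of 6; no reagent atom stays in 7)
Why: Friedel–Crafts acylation with the acid chloride made in the flask: the acylium ion should attack C3 of the arene, which is ortho to one methoxy group, para to the other and equivalent to C5 by symmetry (C4 is meta to both), the new ketone stops a second acylation, and the twofold chlorinated acylpyrrole is too electron-poor to be acylated itself.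

**Step 4**
Reactants: 7 methyl 3-[3-(4,5-dichloro-1H-pyrrole-2-carbonyl)-2,6-dimethoxyphenyl]propanoate
Product: 9 6-(4,5-dichloro-1H-pyrrole-2-carbonyl)-5-hydroxychroman-2-one, via dihydroxy ester 8 (not isolated)
Conditions: BBr3 (6 equiv), CH2Cl2, −78 °C → rt; H2O; crude 8, p-TsOH·H2O (cat.), PhMe, reflux (Dean–Stark)
Reagents that add atoms: none
Why: Cleavage of both aryl methyl ethers with BBr3 is followed by acid-catalysed lactonisation (intramolecular transesterification) under equilibrating conditions, in which the oxygen para to the ketone should close the six-membered ring because the ortho hydroxyl stays locked in its hydrogen bond to the ketone.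

**Step 5**
Reactants: 5 4,5-dichloro-1H-pyrrole-2-carboxylic acid
Product: 11 tert-butyl 2,3-dichloro-5-iodo-1H-pyrrole-1-carboxylate, via free iodopyrrole 10 (not isolated)
Conditions: I2 (1.0 equiv), KI, NaHCO3, H2O/CH2Cl2, rt → 40 °C, dark; organic phase washed (aq. Na2S2O3) and dried; then Boc2O, DMAP (cat.), 0 °C → rt
Reagents that add atoms: iodine, II; di-tert-butyl dicarbonate, CC(C)(C)OC(=O)OC(=O)OC(C)(C)C
Why: Iododecarboxylation, the ipso substitution of a pyrrole-2-carboxylate by electrophilic iodine with loss of CO2, puts the halogen exactly on the carbon that is to become nucleophilic, and immediate DMAP-catalysed N-acylation with Boc2O turns the sensitive N–H trihalopyrrole into a storable carbamate without an acidic proton.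

**Step 6**
Reactants: 9 6-(4,5-dichloro-1H-pyrrole-2-carbonyl)-5-hydroxychroman-2-one; 11 tert-butyl 2,3-dichloro-5-iodo-1H-pyrrole-1-carboxylate
Product: 14 tert-butyl 2,3-dichloro-5-{3-[3-(4,5-dichloro-1H-pyrrole-2-carbonyl)-2,6-dihydroxyphenyl]propanoyl}-1H-pyrrole-1-carboxylate, via pyrrolyl Grignard reagent 12 (not isolated), via bis-magnesium salt 13 (not isolated)
Conditions: 11 (1.3 equiv), i-PrMgCl·LiCl (1.3 equiv), THF, −40 °C; separately 9, i-PrMgCl·LiCl (2.0 equiv), THF, −78 °C; 12 added by cannula to 13, −78 → −20 °C; sat. aq. NH4Cl
Reagents that add atoms: isopropylmagnesium chloride–lithium chloride, CC(C)[Mg]Cl.[Li+].[Cl-] (supplies only Mg and Cl of 12 and 13; no reagent atom stays in 14)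
Why: Iodine–magnesium exchange places magnesium on the pyrrole carbon that carried the iodine, and this carbanion 12 adds to the lactone carbonyl of 13 to give a cyclic 2-oxidochroman adduct that expels the aryloxide, so that the bond between the ketone carbon and pyrrole C2 forms and the second phenol is set free in the same event. The closest known reaction type is the acyl substitution of aryl esters and of dihydrocoumarin-type lactones by one equivalent of an aryl or heteroaryl Grignard reagent at low temperature, which stops at the 2-hydroxyaryl-substituted ketone. No ring is closed and no stereocentre is created; the only ring event is the opening of the temporary six-membered chroman-2-one ring. Chemoselectivity among the carbonyl groups is needed and comes from the substrate: in 13 the diaryl ketone stands between a magnesium phenoxide and a magnesium pyrrolide that both donate into it and is thereby switched off, the carbamate carbonyl is shielded by its tert-butyl group, and the aryloxy-activated lactone is left as the only good electrophile. Single addition is needed as well and should be secured by the low temperature, the near-stoichiometric charge of 12, the lifetime of the cyclic magnesium hemiketal and the crowding of the released ketone by the neighbouring N-Boc group. The position of the iodine fixes the regiochemistry on the pyrrole, and self-acylation of the acyl donor to an indanone is excluded because both arene carbons ortho to the side chain carry oxygen.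

**Step 7**
Reactants: 14 tert-butyl 2,3-dichloro-5-{3-[3-(4,5-dichloro-1H-pyrrole-2-carbonyl)-2,6-dihydroxyphenyl]propanoyl}-1H-pyrrole-1-carboxylate
Product: 15 dihydrotetrachlorizine (target)
Conditions: K2CO3, MeOH, 0 °C → rt, Ar; 1 M HCl
Reagents that add atoms: none
Why: Base-mediated methanolysis of an N-Boc group on a 2-acylpyrrole, an activated carbamate whose pyrrolide is a good leaving group, should be fast at room temperature and, unlike acidolysis, generates no tert-butyl cation that could alkylate the free resorcinol ring.

**Compound list**
1 | 2,6-dimethoxybenzaldehyde | COc1cccc(OC)c1C=O | starting material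
2 | methyl (triphenylphosphoranylidene)acetate | COC(=O)C=P(c1ccccc1)(c1ccccc1)c1ccccc1 | starting material
3 | methyl (E)-3-(2,6-dimethoxyphenyl)prop-2-enoate | COC(=O)/C=C/c1c(OC)cccc1OC | intermediate
4 | methyl 3-(2,6-dimethoxyphenyl)propanoate | COC(=O)CCc1c(OC)cccc1OC | intermediate
5 | 4,5-dichloro-1H-pyrrole-2-carboxylic acid | OC(=O)c1cc(Cl)c(Cl)[nH]1 | starting material
6 | 4,5-dichloro-1H-pyrrole-2-carbonyl chloride | O=C(Cl)c1cc(Cl)c(Cl)[nH]1 | intermediate
7 | methyl 3-[3-(4,5-dichloro-1H-pyrrole-2-carbonyl)-2,6-dimethoxyphenyl]propanoate | COC(=O)CCc1c(OC)ccc(C(=O)c2cc(Cl)c(Cl)[nH]2)c1OC | intermediate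
8 | methyl 3-[3-(4,5-dichloro-1H-pyrrole-2-carbonyl)-2,6-dihydroxyphenyl]propanoate | COC(=O)CCc1c(O)ccc(C(=O)c2cc(Cl)c(Cl)[nH]2)c1O | intermediate
9 | 6-(4,5-dichloro-1H-pyrrole-2-carbonyl)-5-hydroxychroman-2-one | O=C1CCc2c(O1)ccc(C(=O)c3cc(Cl)c(Cl)[nH]3)c2O | intermediate
10 | 2,3-dichloro-5-iodo-1H-pyrrole | Clc1cc(I)[nH]c1Cl | intermediate
11 | tert-butyl 2,3-dichloro-5-iodo-1H-pyrrole-1-carboxylate | CC(C)(C)OC(=O)n1c(I)cc(Cl)c1Cl | intermediate
12 | [1-(tert-butoxycarbonyl)-4,5-dichloro-1H-pyrrol-2-yl]magnesium chloride (LiCl complex) | CC(C)(C)OC(=O)n1c([Mg]Cl)cc(Cl)c1Cl | intermediate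
13 | O,N-bis(chloromagnesium) salt of 9 | O=C1CCc2c(O1)ccc(C(=O)c3cc(Cl)c(Cl)n3[Mg]Cl)c2O[Mg]Cl | intermediate
14 | tert-butyl 2,3-dichloro-5-{3-[3-(4,5-dichloro-1H-pyrrole-2-carbonyl)-2,6-dihydroxyphenyl]propanoyl}-1H-pyrrole-1-carboxylate | CC(C)(C)OC(=O)n1c(C(=O)CCc2c(O)ccc(C(=O)c3cc(Cl)c(Cl)[nH]3)c2O)cc(Cl)c1Cl | intermediate
15 | dihydrotetrachlorizine, 1-(4,5-dichloro-1H-pyrrol-2-yl)-3-[3-(4,5-dichloro-1H-pyrrole-2-carbonyl)-2,6-dihydroxyphenyl]propan-1-one | O=C(CCc1c(O)ccc(C(=O)c2cc(Cl)c(Cl)[nH]2)c1O)c1cc(Cl)c(Cl)[nH]1 | target

Total step count: 7. Longest linear sequence: 6 steps (1, 2, 3, 4, 6, 7, counted from 1).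

**Steps most likely to fail**

**Risk A (step 6).**
- The Grignard reagent may add a second time once the hemiketal has collapsed.
- The lactone α-CH2 group may transfer a proton to the carbanion.
- The bis-magnesium salt may dissolve poorly.

The fallback sets out from 9 and comes back at 14. The lactone is opened with N,O-dimethylhydroxylamine hydrochloride and i-PrMgCl (THF, −20 °C) to the Weinreb amide 3-[3-(4,5-dichloro-1H-pyrrole-2-carbonyl)-2,6-dihydroxyphenyl]-N-methoxy-N-methylpropanamide F1. i-PrMgCl·LiCl (3 equiv, −78 °C) turns this into the tris(chloromagnesium) salt of the amide F2, to which 12 is added. The five-membered magnesium chelate of the tetrahedral adduct should survive until the quench, so over-addition is excluded by mechanism rather than by stoichiometry. Aqueous NH4Cl then releases 14.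

**Risk B (step 5).**
- The N-unsubstituted trihalopyrrole may decompose before it is protected.
- Iodination may compete at the free β-carbon.

The fallback sets out from 5 and comes back at 15. Protodecarboxylation of 5 (2-aminoethanol, about 170 °C, short contact time, N2) should give 2,3-dichloro-1H-pyrrole F3. This is kept in cold ether solution and deprotonated at once with EtMgBr to (2,3-dichloro-1H-pyrrol-1-yl)magnesium bromide F4. The ambident pyrrolide is then C-acylated at its only free α-carbon by 13 (THF/toluene, 0 °C → rt), which is the known C2-acylation of pyrrolylmagnesium halides with activated esters. A second equivalent of the pyrrolide takes up the proton that is released, and the resulting product anion resists further attack. Acidic work-up gives 15 directly, without iodine, Boc or step 7.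

**Risk C (step 3).**
- The N–H acid chloride may condense with itself.
- The strongly stabilised acylium ion may attack sluggishly.
- AlCl3 may cleave the ethers prematurely.

The fallback sets out from 4 and comes back at 9. Compound 4 is demethylated and lactonised first (BBr3, CH2Cl2; then p-TsOH, PhMe, reflux) to 5-hydroxychroman-2-one F5. O-Acylation with 6 (pyridine, CH2Cl2, 0 °C) gives 2-oxochroman-5-yl 4,5-dichloro-1H-pyrrole-2-carboxylate F6. A Fries rearrangement (AlCl3 or TiCl4, chlorobenzene, 80–120 °C) then moves the acyl group to C6, ortho to the phenol oxygen under chelation control, to give 9.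

**Further compounds**
F1 | step 6 | 3-[3-(4,5-dichloro-1H-pyrrole-2-carbonyl)-2,6-dihydroxyphenyl]-N-methoxy-N-methylpropanamide | CON(C)C(=O)CCc1c(O)ccc(C(=O)c2cc(Cl)c(Cl)[nH]2)c1O
F2 | step 6 | tris(chloromagnesium) salt of the amide F1 | CON(C)C(=O)CCc1c(O[Mg]Cl)ccc(C(=O)c2cc(Cl)c(Cl)n2[Mg]Cl)c1O[Mg]Cl
F3 | step 5 | 2,3-dichloro-1H-pyrrole | Clc1cc[nH]c1Cl
F4 | step 5 | (2,3-dichloro-1H-pyrrol-1-yl)magnesium bromide | Clc1ccn([Mg]Br)c1Cl
F5 | step 3 | 5-hydroxychroman-2-one | O=C1CCc2c(O)cccc2O1
F6 | step 3 | 2-oxochroman-5-yl 4,5-dichloro-1H-pyrrole-2-carboxylate | O=C1CCc2c(OC(=O)c3cc(Cl)c(Cl)[nH]3)cccc2O1
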